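Ring A of the octahydronaphthalene core (C1–C4, C4a, C8a; C1=C8a, quaternary C2) is closed at C4–C4a by an Ireland–Claisen ring contraction. The precursor is a δ-lactone: C1 carries the ring oxygen and a cyclohexenyl group (ring B, C8a=C4a) made from (S)-carvone, and C4 is the lactone α-carbon. The step exploits the fact that the C4–C4a bond lies allylic to C1=C8a: one [3,3] shift forms C4–C4a, creates C1=C8a and sets C4a. The C2/benzylic stereodiad is built beforehand on a dihydrocoumarin template, and the surplus carboxyl on C4 is then removed by Barton decarboxylation.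

Key step: step 9

Remark on the chemistry: atom numbers C1–C8a refer to the octahydronaphthalene core of the target (C5 bears the oxygenated isopropyl group, C8 the methyl group, C1' is the benzylic carbon); the sense of induction of the chiral ligands in steps 1 and 8 is assumed to be selectable through the ligand enantiomer.

Step 1
Reactants: 1 5,7-dimethoxycoumarin; 2 isobutylmagnesium bromide
Product: 3 (4S)-4-isobutyl-5,7-dimethoxychroman-2-one
Conditions: iBuMgBr, CuBr·SMe2 (5 mol%), 1-[2-(diphenylphosphino)ferrocenyl]ethyldicyclohexylphosphine (Josiphos, 6 mol%), tBuOMe, −72 °C; then H2O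
Reagents that add atoms: isobutylmagnesium bromide, CC(C)C[Mg]Br
Why: Copper-catalysed asymmetric conjugate addition of a Grignard reagent to the coumarin enoate, in which the chiral diphosphine–copper complex selects the face of C3=C4 and so sets C4 (the later benzylic carbon C1') as S, the ligand enantiomer being chosen for this sense.

Step 2
Reactants: 3 (4S)-4-isobutyl-5,7-dimethoxychroman-2-one; 4 methyl acrylate
Product: 5 methyl 3-[(3S,4S)-4-isobutyl-5,7-dimethoxy-2-oxochroman-3-yl]propanoate (3,4-trans)
Conditions: LDA, THF, −78 °C; methyl acrylate, −78 °C; AcOH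
Reagents that add atoms: methyl acrylate, C=CC(=O)OC
Why: Michael addition of the lithium lactone enolate to the acrylate installs the three-carbon ester arm (future C3, C4 and the temporary carboxyl) anti to the pseudoaxial isobutyl group; this centre is made planar again in step 3.

Step 3
Reactants: 5 methyl 3-[(3S,4S)-4-isobutyl-5,7-dimethoxy-2-oxochroman-3-yl]propanoate; 6 iodomethane
Product: 7 methyl 3-[(3R,4R)-4-isobutyl-5,7-dimethoxy-3-methyl-2-oxochroman-3-yl]propanoate (3-methyl trans to 4-isobutyl)
Conditions: NaHMDS, THF, −78 °C; MeI, −78 → −20 °C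
Reagents that add atoms: iodomethane, CI
Why: Enolate alkylation in which the more acidic α-proton of the aryl lactone is removed in preference to those of the methyl ester, and iodomethane attacks anti to the 4-isobutyl group (held pseudoaxial by the peri methoxy group), which sets the quaternary centre (future C2) with methyl trans and the ester arm cis to isobutyl.

Step 4
Reactants: 7 methyl 3-[(3R,4R)-4-isobutyl-5,7-dimethoxy-3-methyl-2-oxochroman-3-yl]propanoate
Product: 8 methyl 3-[(3R,4R)-2-hydroxy-4-isobutyl-5,7-dimethoxy-3-methylchroman-3-yl]propanoate (lactol, both anomers)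
Conditions: LiAlH(OtBu)3, THF, −20 → 0 °C; then H2O
Reagents that add atoms: none
Why: Chemoselective hydride reduction, since lithium tri-tert-butoxyaluminium hydride takes an activated aryl ester to the aldehyde level (here held as the lactol) and should leave the alkyl methyl ester untouched; no skeletal stereocentre is affected.

Step 5
Reactants: 8 the lactol; 6 iodomethane
Product: 9 methyl (4R,5R)-4-formyl-4,7-dimethyl-5-(2,4,6-trimethoxyphenyl)octanoate
Conditions: MeI, K2CO3, DMF, 40 °C
Reagents that add atoms: iodomethane, CI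
Why: Williamson O-methylation, in which carbonate opens the lactol to the phenoxide–aldehyde, the phenoxide is trapped by iodomethane, and the non-enolisable α-quaternary aldehyde is released without risk to the two stereocentres.

Step 6
Reactants: 10 (S)-carvone
Product: 11 (2R,5S)-2-methyl-5-(prop-1-en-2-yl)cyclohexan-1-one (cis-dihydrocarvone)
Conditions: ene-reductase OYE1, NADP+ (cat.), glucose, glucose dehydrogenase, phosphate buffer (pH 7), 30 °C
Reagents that add atoms: none
Why: Enzymatic conjugate reduction by an old-yellow-enzyme ene-reductase, which adds hydride to C3 and a proton to C2 under active-site control and so sets C2 as R (methyl cis to the isopropenyl group), the epimer that thermodynamic control does not favour.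

Step 7
Reactants: 11 (2R,5S)-dihydrocarvone; 12 N-phenylbis(trifluoromethanesulfonimide)
Product: 13 (3S,6R)-6-methyl-3-(prop-1-en-2-yl)cyclohex-1-en-1-yl trifluoromethanesulfonate
Conditions: LDA, THF, −78 °C; PhNTf2, −78 → 0 °C
Reagents that add atoms: N-phenylbis(trifluoromethanesulfonimide), O=S(=O)(N(c1ccccc1)S(=O)(=O)C(F)(F)F)C(F)(F)F
Why: Kinetic enolate formation at the less substituted α-carbon followed by O-sulfonylation gives the enol triflate regioselectively, and the epimerisable methyl-bearing centre (future C8) is never deprotonated.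

Step 8
Reactants: 9 the aldehyde ester; 13 the enol triflate
Product: 15 (5R,6R)-5-methyl-5-[(1S)-3-methyl-1-(2,4,6-trimethoxyphenyl)butyl]-6-[(3S,6R)-6-methyl-3-(prop-1-en-2-yl)cyclohex-1-en-1-yl]oxan-2-one, via hydroxy ester 14 (not isolated)
Conditions: CrCl2 (4 equiv), NiCl2 (2 mol%), (S)-N-[2-(4-isopropyl-4,5-dihydrooxazol-2-yl)-6-methylphenyl]methanesulfonamide, Et3N, THF, rt; then PPTS (cat.), PhMe, 70 °C
Reagents that add atoms: none
Why: Nozaki–Hiyama–Kishi coupling, in which the alkenyl triflate is activated by nickel, transferred to chromium and added chemoselectively to the aldehyde (the ester is inert), the chiral sulfonamide–chromium complex being chosen to give the (R)-carbinol at the future C1, followed by acid-catalysed δ-lactonisation helped by the quaternary neighbour.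

Step 9
Reactants: 15 the δ-lactone
Product: 18 the ring A acid, i.e. the C4-carboxylic acid of compound 20 (CO2H on C4 cis to the C2 methyl group, trans to H-4a), via silyl ketene acetal 16 (not isolated), via trimethylsilyl ester 17 (not isolated)
Conditions: LDA, TMSCl/Et3N, THF, −78 °C → rt; PhMe, 110 °C; 1 M HCl
Reagents that add atoms: none
Why: LDA deprotonates C4 of the lactone and the enolate is O-silylated to the cyclic silyl ketene acetal 16, whose C4=C(OSi)–O–C1–C8a=C4a array undergoes a concerted suprafacial [3,3] sigmatropic shift on heating. This is the Ireland–Claisen rearrangement in its lactone (ring-contracting) form, a known reaction type for 6-alkenyl δ-lactones and 6-alkenyl-1,4-dioxan-2-ones. Ring A is closed by pericyclic C4–C4a bond formation through a boat-like, bicyclo[2.2.2]octane-type transition state enforced by the lactone ring, while the C1–O bond breaks and C1=C8a appears. The new stereocentre C4a is controlled by the (R)-carbinol carbon C1, because C4 must add to the face of the ring B alkene from which the oxygen leaves; this face is anti to the C8 methyl and C5 isopropenyl groups (matched case), and the carboxyl-bearing centre formed at C4 is removed in step 10. The step needs regioselective enolisation (C4 is the only enolisable position, C2 being quaternary) and O- rather than C-silylation; the bulky benzylic group on C2 points away from the silyloxy bridge, so the required transition state is also the less hindered one.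

Step 10
Reactants: 18 the ring A acid
Product: 20 2-[(1S)-1-[(2S,4aR,5S,8R)-2,8-dimethyl-5-(prop-1-en-2-yl)-2,3,4,4a,5,6,7,8-octahydronaphthalen-2-yl]-3-methylbutyl]-1,3,5-trimethoxybenzene, via thiohydroxamate ester 19 (not isolated)
Conditions: N-hydroxypyridine-2-thione, DCC, DMAP (cat.), CH2Cl2, rt, dark; then tBuSH, PhH, visible light, rt
Reagents that add atoms: none
Why: Barton reductive decarboxylation, in which the thiohydroxamate ester fragments under light to the secondary C4 radical that abstracts hydrogen from the thiol, so the surplus carboxyl and its stereocentre disappear while C4a and the alkenes stay untouched.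

Step 11
Reactants: 20 the trimethoxyarene; 21 N-bromosuccinimide
Product: 22 2,4-dibromo-1,3,5-trimethoxy-6-[(1S)-1-[(2S,4aR,5S,8R)-2,8-dimethyl-5-(prop-1-en-2-yl)-2,3,4,4a,5,6,7,8-octahydronaphthalen-2-yl]-3-methylbutyl]benzene
Conditions: NBS (2.05 equiv), MeCN, −20 °C, dark
Reagents that add atoms: N-bromosuccinimide, O=C1CCC(=O)N1Br
Why: Electrophilic aromatic bromination, in which the two ring positions flanked by methoxy groups should react with NBS far faster than the hindered trisubstituted alkene or the isopropenyl group.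

Step 12
Reactants: 22 the dibromide; 23 dioxygen
Product: 24 2-[(1S,4R,4aR,6S)-6-[(1S)-1-(3,5-dibromo-2,4,6-trimethoxyphenyl)-3-methylbutyl]-4,6-dimethyl-1,2,3,4,4a,5,6,7-octahydro... ] replaced by description: the tertiary alcohol of 22, in which the C5 isopropenyl group is hydrated to 2-hydroxypropan-2-yl (centres 1'S,2S,4aR,5S,8R)
Conditions: Co(acac)2 (20 mol%), PhSiH3, O2 (1 atm), THF, rt
Reagents that add atoms: dioxygen, O=O
Why: Mukaiyama hydration, in which hydrogen atom transfer from a cobalt hydride to the 1,1-disubstituted alkene gives the tertiary radical that is trapped by O2 and reduced to the Markovnikov alcohol, while the hindered trisubstituted C1=C8a alkene should react much more slowly and C5 is not touched.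

Step 13
Reactants: 24 the dibromo alcohol; 25 N,N-dimethylformamide
Product: 26 5-[(1S)-1-[(2S,4aR,5S,8R)-5-(2-hydroxypropan-2-yl)-2,8-dimethyl-2,3,4,4a,5,6,7,8-octahydronaphthalen-2-yl]-3-methylbutyl]-2,4,6-trimethoxybenzene-1,3-dicarbaldehyde
Conditions: tBuLi (5.5 equiv), THF, −78 °C; DMF, −78 → 0 °C; then H2O
Reagents that add atoms: N,N-dimethylformamide, CN(C)C=O
Why: Twofold bromine–lithium exchange (after deprotonation of the alcohol) and formylation of the dilithio arene with DMF install both aldehydes under non-acidic conditions that spare the tertiary alcohol and the alkene.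

Step 14
Reactants: 26 the tri-O-methyl ether
Product: 27 5-[(1S)-1-[(2S,4aR,5S,8R)-5-(2-hydroxypropan-2-yl)-2,8-dimethyl-2,3,4,4a,5,6,7,8-octahydronaphthalen-2-yl]-3-methylbutyl]-2,4,6-trihydroxybenzene-1,3-dicarbaldehyde (target)
Conditions: NaSEt (excess), DMF, 120 °C; then cold 1 M HCl
Reagents that add atoms: none
Why: Nucleophilic demethylation (SN2 at methyl) by thiolate, made easy because every methoxy group is ortho or para to a formyl group, and free of the Lewis or protic acids that could ionise the tertiary alcohol or add a phenol to C1=C8a.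

Compound list

1 | 5,7-dimethoxycoumarin | COc1cc(OC)c2C=CC(=O)Oc2c1 | starting material
2 | isobutylmagnesium bromide | CC(C)C[Mg]Br | starting material
3 | (4S)-4-isobutyl-5,7-dimethoxychroman-2-one | CC(C)C[C@H](c1c(OC)cc(OC)cc1O2)CC2=O | intermediate
4 | methyl acrylate | C=CC(=O)OC | starting material
5 | methyl 3-[(3S,4S)-4-isobutyl-5,7-dimethoxy-2-oxochroman-3-yl]propanoate | CC(C)C[C@H](c1c(OC)cc(OC)cc1O2)[C@H](CCC(=O)OC)C2=O | intermediate
6 | iodomethane | CI | starting material
7 | methyl 3-[(3R,4R)-4-isobutyl-5,7-dimethoxy-3-methyl-2-oxochroman-3-yl]propanoate | CC(C)C[C@H](c1c(OC)cc(OC)cc1O2)[C@](CCC(=O)OC)(C)C2=O | intermediate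
8 | methyl 3-[(3R,4R)-2-hydroxy-4-isobutyl-5,7-dimethoxy-3-methylchroman-3-yl]propanoate (lactol, anomer mixture) | CC(C)C[C@H](c1c(OC)cc(OC)cc1O2)[C@](CCC(=O)OC)(C)C2O | intermediate
9 | methyl (4R,5R)-4-formyl-4,7-dimethyl-5-(2,4,6-trimethoxyphenyl)octanoate | CC(C)C[C@H](c1c(OC)cc(OC)cc1OC)[C@](CCC(=O)OC)(C)C=O | intermediate
10 | (S)-carvone | CC1=CC[C@@H](CC1=O)C(C)=C | starting material
11 | (2R,5S)-2-methyl-5-(prop-1-en-2-yl)cyclohexan-1-one | O=C1[C@H](C)CC[C@H](C(C)=C)C1 | intermediate
12 | N-phenylbis(trifluoromethanesulfonimide) | O=S(=O)(N(c1ccccc1)S(=O)(=O)C(F)(F)F)C(F)(F)F | starting material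
13 | (3S,6R)-6-methyl-3-(prop-1-en-2-yl)cyclohex-1-en-1-yl trifluoromethanesulfonate | C[C@@H]1CC[C@H](C(C)=C)C=C1OS(=O)(=O)C(F)(F)F | intermediate
14 | methyl (4R,5S)-4-[(R)-hydroxy[(3S,6R)-6-methyl-3-(prop-1-en-2-yl)cyclohex-1-en-1-yl]methyl]-4,7-dimethyl-5-(2,4,6-trimethoxyphenyl)octanoate | CC(C)C[C@H](c1c(OC)cc(OC)cc1OC)[C@](CCC(=O)OC)(C)[C@@H](O)C1=C[C@@H](C(C)=C)CC[C@H]1C | intermediate
15 | (5R,6R)-5-methyl-5-[(1S)-3-methyl-1-(2,4,6-trimethoxyphenyl)butyl]-6-[(3S,6R)-6-methyl-3-(prop-1-en-2-yl)cyclohex-1-en-1-yl]oxan-2-one | CC(C)C[C@H](c1c(OC)cc(OC)cc1OC)[C@]1(C)[C@H](C2=C[C@@H](C(C)=C)CC[C@H]2C)OC(=O)CC1 | intermediate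
16 | cyclic O-trimethylsilyl ketene acetal of lactone 15 (6-trimethylsilyloxy-3,4-dihydro-2H-pyran, stereocentres as in 15) | CC(C)C[C@H](c1c(OC)cc(OC)cc1OC)[C@]1(C)[C@H](C2=C[C@@H](C(C)=C)CC[C@H]2C)OC(O[Si](C)(C)C)=CC1 | intermediate
17 | trimethylsilyl ester of acid 18 | CC(C)C[C@H](c1c(OC)cc(OC)cc1OC)[C@]1(C)C=C2[C@H](C)CC[C@H](C(C)=C)[C@H]2[C@@H](C(=O)O[Si](C)(C)C)C1 | intermediate
18 | C4-carboxylic acid of 20 (CO2H cis to the C2 methyl group, trans to H-4a; other centres as in 20) | CC(C)C[C@H](c1c(OC)cc(OC)cc1OC)[C@]1(C)C=C2[C@H](C)CC[C@H](C(C)=C)[C@H]2[C@@H](C(=O)O)C1 | intermediate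
19 | 2-thioxopyridin-1(2H)-yl ester of acid 18 | CC(C)C[C@H](c1c(OC)cc(OC)cc1OC)[C@]1(C)C=C2[C@H](C)CC[C@H](C(C)=C)[C@H]2[C@@H](C(=O)ON3C=CC=CC3=S)C1 | intermediate
20 | 2-[(1S)-1-[(2S,4aR,5S,8R)-2,8-dimethyl-5-(prop-1-en-2-yl)-2,3,4,4a,5,6,7,8-octahydronaphthalen-2-yl]-3-methylbutyl]-1,3,5-trimethoxybenzene | CC(C)C[C@H](c1c(OC)cc(OC)cc1OC)[C@]1(C)C=C2[C@H](C)CC[C@H](C(C)=C)[C@H]2CC1 | intermediate
21 | N-bromosuccinimide | O=C1CCC(=O)N1Br | starting material
22 | dibromide of 20 (bromine on both free ring positions of the arene) | CC(C)C[C@H](c1c(OC)c(Br)c(OC)c(Br)c1OC)[C@]1(C)C=C2[C@H](C)CC[C@H](C(C)=C)[C@H]2CC1 | intermediate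
23 | dioxygen | O=O | starting material
24 | tertiary alcohol of 22 (C5 bears 2-hydroxypropan-2-yl; centres 1'S,2S,4aR,5S,8R) | CC(C)C[C@H](c1c(OC)c(Br)c(OC)c(Br)c1OC)[C@]1(C)C=C2[C@H](C)CC[C@H](C(C)(C)O)[C@H]2CC1 | intermediate
25 | N,N-dimethylformamide | CN(C)C=O | starting material
26 | tri-O-methyl ether of the target (2,4,6-trimethoxybenzene-1,3-dicarbaldehyde) | CC(C)C[C@H](c1c(OC)c(C=O)c(OC)c(C=O)c1OC)[C@]1(C)C=C2[C@H](C)CC[C@H](C(C)(C)O)[C@H]2CC1 | intermediate
27 | 5-[(1S)-1-[(2S,4aR,5S,8R)-5-(2-hydroxypropan-2-yl)-2,8-dimethyl-2,3,4,4a,5,6,7,8-octahydronaphthalen-2-yl]-3-methylbutyl]-2,4,6-trihydroxybenzene-1,3-dicarbaldehyde | CC(C)C[C@H](c1c(O)c(C=O)c(O)c(C=O)c1O)[C@]1(C)C=C2[C@H](C)CC[C@H](C(C)(C)O)[C@H]2CC1 | target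

Correction to the Product line of step 12, which should read: 24 the tertiary alcohol of dibromide 22, in which the C5 isopropenyl group is hydrated to 2-hydroxypropan-2-yl (centres 1'S,2S,4aR,5S,8R).

Total step count: 14. Longest linear sequence: 12 steps (steps 1–5, then 8–14); steps 6–7 form the short branch.

Steps most likely to fail

Step 9 (key step). The lactone enolate may be C-silylated or decompose before the boat transition state is reached, or the hindered quaternary neighbour may slow the shift so that the ketene acetal is lost on prolonged heating. Fallback, a palladium-catalysed ring closure in place of the sigmatropic one: it sets out from hydroxy ester 14, isolated by leaving out the PPTS treatment of step 8. Methyl chloroformate and pyridine give the allylic methyl carbonate F1. LDA added to F1 and TMSCl at −78 °C gives the silyl ketene acetal F2. Pd(PPh3)4 in THF at 60 °C then ionises the carbonate with inversion; the released methoxide frees the ester enolate, which attacks the allyl unit at C4a on the face opposite to palladium (six-membered ring in preference to the four-membered alternative at C1) and gives the methyl ester F3 by intramolecular Tsuji–Trost alkylation. Hydrolysis with LiOH returns to acid 18.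

Step 8. The two partners are both hindered, so the coupling may be slow, and facial control by the chiral chromium complex over the α-quaternary aldehyde may be poor. Fallback, reagent-controlled reduction in place of stereoselective C–C bond formation: it sets out from aldehyde 9 and triflate 13. The coupling is run without the chiral ligand (CrCl2, NiCl2 cat., DMF) and should give 14 together with the carbinol epimer F4. Dess–Martin periodinane oxidises the mixture to the single enone F5. Corey–Bakshi–Shibata reduction with (R)-2-methyl-CBS-oxazaborolidine and catecholborane (the quaternary carbon taken as the large group) gives 14, which is lactonised with PPTS to return to lactone 15.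

Step 1. The peri methoxy group and the electron-rich ring may make the coumarin unreactive toward the alkylcopper species and may erode enantiofacial discrimination. Fallback, a rhodium-catalysed addition of an sp2 boron reagent followed by hydrogenation: it sets out from coumarin 1. Asymmetric 1,4-addition of 2-methylprop-1-enylboronic acid (Rh(acac)(C2H4)2, SEGPHOS, dioxane/H2O, 60 °C) gives the 4-alkenyl dihydrocoumarin F6, and hydrogenation over palladium on carbon (Pd/C, H2, EtOAc) returns to compound 3.

Further compounds

F1 | step 9 | allylic methyl carbonate of hydroxy ester 14 | CC(C)C[C@H](c1c(OC)cc(OC)cc1OC)[C@](CCC(=O)OC)(C)[C@@H](OC(=O)OC)C1=C[C@@H](C(C)=C)CC[C@H]1C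
F2 | step 9 | O-trimethylsilyl ketene acetal of carbonate F1 | CC(C)C[C@H](c1c(OC)cc(OC)cc1OC)[C@](CC=C(OC)O[Si](C)(C)C)(C)[C@@H](OC(=O)OC)C1=C[C@@H](C(C)=C)CC[C@H]1C
F3 | step 9 | methyl ester of acid 18 (C4 configuration not defined) | CC(C)C[C@H](c1c(OC)cc(OC)cc1OC)[C@]1(C)C=C2[C@H](C)CC[C@H](C(C)=C)[C@H]2C(C(=O)OC)C1
F4 | step 8 | carbinol epimer of hydroxy ester 14 ((S)-carbinol) | CC(C)C[C@H](c1c(OC)cc(OC)cc1OC)[C@](CCC(=O)OC)(C)[C@H](O)C1=C[C@@H](C(C)=C)CC[C@H]1C
F5 | step 8 | enone (ketone at the carbinol carbon of 14) | CC(C)C[C@H](c1c(OC)cc(OC)cc1OC)[C@](CCC(=O)OC)(C)C(=O)C1=C[C@@H](C(C)=C)CC[C@H]1C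
F6 | step 1 | (4R)-5,7-dimethoxy-4-(2-methylprop-1-en-1-yl)chroman-2-one | CC(C)=C[C@H](c1c(OC)cc(OC)cc1O2)CC2=O
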